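**Retrosynthetic overview**

1. Ring C (C2–O1): the (2S)-flavanone is opened by retro-oxa-Michael to an achiral, unprotected 2',6'-dihydroxychalcone. In the forward direction this is a catalyst-controlled, chalcone-isomerase-like ring closure run as the very last step, so the only stereocentre is made once and meets no later reagent.
2. Cα=Cβ: Claisen–Schmidt disconnection of the chalcone to benzaldehyde and a bis-C-benzylated acetophenone.
3. Two Ar–CH2 bonds on ring A: o-quinone-methide Friedel–Crafts disconnection (as in the presumed biogenesis of C-benzyl flavonoids) to 2',6'-dihydroxy-4'-methoxyacetophenone and two equivalents of a "dimeric" salicyl alcohol.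
4. Dimeric salicyl alcohol: ester reduction, then Ar–CH2 disconnection (para to OH) to saligenin and methyl salicylate.
5. Ring order: all six benzene rings are bought. Ring C is the only ring made and is closed last; ring A is symmetric in the chalcone, so either ortho-hydroxyl gives the same flavanone.

Assumption: the SMILES is read as the (2S)-flavanone with 5-OH, 7-OMe and identical 2-hydroxy-5-(2-hydroxybenzyl)benzyl groups on C6 and C8; saligenin, methyl salicylate, 2',6'-dihydroxy-4'-methoxyacetophenone and benzaldehyde are taken as cheap catalogue chemicals.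

**Route**

Step 1
Reactants: 1 2-hydroxybenzyl alcohol (saligenin); 2 methyl salicylate (30 equiv, also the solvent)
Product: 4 methyl 2-hydroxy-5-(2-hydroxybenzyl)benzoate, via o-quinone methide 3 (not isolated)
Conditions: p-toluenesulfonic acid monohydrate (5 mol %), neat 2, 90 °C, 1 added over 6 h; excess 2 distilled off in vacuo, chromatography
Reagents that add atoms: none
Why: Acid-catalysed dehydration of 1 gives o-quinone methide 3, which undergoes Friedel–Crafts hydroxybenzylation of methyl salicylate at C5 (para to OH and meta to the ester, the usual site of electrophilic substitution of salicylates), the large excess of 2 and slow addition of 1 suppressing self-condensation; no stereocentre is formed.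

Step 2
Reactants: 4 methyl 2-hydroxy-5-(2-hydroxybenzyl)benzoate
Product: 5 2-(hydroxymethyl)-4-(2-hydroxybenzyl)phenol
Conditions: LiAlH4 (3 equiv), THF, 0 °C → rt; cold 1 M HCl quench
Reagents that add atoms: none
Why: Hydride reduction of an ester with LiAlH4 converts the salicylate into the salicyl alcohol (the phenols are only deprotonated and the diarylmethane is inert), giving a latent o-quinone methide; no stereocentre is formed.

Step 3
Reactants: 5 2-(hydroxymethyl)-4-(2-hydroxybenzyl)phenol (2.2 equiv); 6 1-(2,6-dihydroxy-4-methoxyphenyl)ethanone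
Product: 9 1-{2,6-dihydroxy-3,5-bis[2-hydroxy-5-(2-hydroxybenzyl)benzyl]-4-methoxyphenyl}ethanone, via side-chain o-quinone methide 7 (not isolated), via mono-benzylated ketone 8 (not isolated)
Conditions: ZnCl2 (3 equiv), 1,4-dioxane, 80 °C, 5 added over 3 h
Reagents that add atoms: none
Why: ZnCl2 ionises 5 to o-quinone methide 7, which is captured in a biomimetic Friedel–Crafts C-hydroxybenzylation by the phloroglucinol-type ring of 6 at its only two free, equivalent positions (C3 then C5, through 8), this ring being far more nucleophilic than the simple phenol rings of 5 so that cross-coupling beats oligomerisation; no stereocentre is formed.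

Step 4
Reactants: 9 1-{2,6-dihydroxy-3,5-bis[2-hydroxy-5-(2-hydroxybenzyl)benzyl]-4-methoxyphenyl}ethanone; 10 benzaldehyde (3 equiv)
Product: 12 (E)-1-{2,6-dihydroxy-3,5-bis[2-hydroxy-5-(2-hydroxybenzyl)benzyl]-4-methoxyphenyl}-3-phenylprop-2-en-1-one, via β-hydroxy ketone 11 (not isolated)
Conditions: KOH (50% aq, 20 equiv), EtOH, 0 °C → rt, 48 h, Ar; poured onto ice/1 M HCl (pH 3), cold rapid work-up
Reagents that add atoms: none
Why: Claisen–Schmidt (crossed aldol) condensation in which the methyl-ketone enolate of the polyphenoxide adds to non-enolisable benzaldehyde and adduct 11 loses water by E1cB to the thermodynamic (E)-enone, the strongly basic medium holding the 2',6'-dihydroxychalcone ring-open as its phenoxide until the cold acid quench; no sp3 stereocentre is formed.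

Step 5
Reactants: 12 (E)-1-{2,6-dihydroxy-3,5-bis[2-hydroxy-5-(2-hydroxybenzyl)benzyl]-4-methoxyphenyl}-3-phenylprop-2-en-1-one
Product: 13 (2S)-5-hydroxy-6,8-bis[2-hydroxy-5-(2-hydroxybenzyl)benzyl]-7-methoxy-2-phenylchroman-4-one (5''-(2''''-hydroxybenzyl)uvarinol)
Conditions: 1-[3,5-bis(trifluoromethyl)phenyl]-3-(6'-methoxycinchonan-9-yl)thiourea (thiourea of 9-amino-9-deoxy-epi-quinidine or -epi-quinine, C29H28F6N4OS, 10 mol %, the pseudo-enantiomer that gives 13), CH2Cl2/toluene 1:1 (5% THF to dissolve), −20 °C, 36 h; cold SiO2 filtration to remove the catalyst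
Reagents that add atoms: none
Why: Proposed new method: a chalcone-isomerase-like 6-endo-trig intramolecular oxa-Michael addition in which the quinuclidine nitrogen acts as general base on one of the two homotopic ortho-hydroxyls while the thiourea hydrogen-bonds the enone carbonyl (already polarised by the chelating second hydroxyl), so that the phenoxide is delivered to the si face of C-β and the ammonium protonates the enol, fixing C2 as (S), and the 5-OH···O=C4 chelate of the product makes closure effectively irreversible at −20 °C so the kinetic ee is kept; closest known reaction type: cinchona-alkaloid-thiourea-catalysed enantioselective intramolecular oxa-Michael cyclisation of 2'-hydroxychalcones to flavanones.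

**Compound list**

1 | 2-hydroxybenzyl alcohol (saligenin) | OCc1ccccc1O | starting material
2 | methyl salicylate | COC(=O)c1ccccc1O | starting material
3 | o-quinone methide, 6-methylidenecyclohexa-2,4-dien-1-one (not isolated) | C=C1C=CC=CC1=O | intermediate
4 | methyl 2-hydroxy-5-(2-hydroxybenzyl)benzoate | COC(=O)c1cc(Cc2ccccc2O)ccc1O | intermediate
5 | 2-(hydroxymethyl)-4-(2-hydroxybenzyl)phenol | OCc1cc(Cc2ccccc2O)ccc1O | intermediate
6 | 1-(2,6-dihydroxy-4-methoxyphenyl)ethanone (2',6'-dihydroxy-4'-methoxyacetophenone) | COc1cc(O)c(C(C)=O)c(O)c1 | starting material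
7 | side-chain o-quinone methide, 4-(2-hydroxybenzyl)-6-methylidenecyclohexa-2,4-dien-1-one (not isolated) | C=C1C=C(Cc2ccccc2O)C=CC1=O | intermediate
8 | mono-benzylated ketone, 1-{2,6-dihydroxy-3-[2-hydroxy-5-(2-hydroxybenzyl)benzyl]-4-methoxyphenyl}ethanone (not isolated) | COc1cc(O)c(C(C)=O)c(O)c1Cc1cc(Cc2ccccc2O)ccc1O | intermediate
9 | 1-{2,6-dihydroxy-3,5-bis[2-hydroxy-5-(2-hydroxybenzyl)benzyl]-4-methoxyphenyl}ethanone | COc1c(Cc2cc(Cc3ccccc3O)ccc2O)c(O)c(C(C)=O)c(O)c1Cc1cc(Cc2ccccc2O)ccc1O | intermediate
10 | benzaldehyde | O=Cc1ccccc1 | starting material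
11 | β-hydroxy ketone, racemic 1-{2,6-dihydroxy-3,5-bis[2-hydroxy-5-(2-hydroxybenzyl)benzyl]-4-methoxyphenyl}-3-hydroxy-3-phenylpropan-1-one (not isolated) | COc1c(Cc2cc(Cc3ccccc3O)ccc2O)c(O)c(C(=O)CC(O)c2ccccc2)c(O)c1Cc1cc(Cc2ccccc2O)ccc1O | intermediate
12 | (E)-1-{2,6-dihydroxy-3,5-bis[2-hydroxy-5-(2-hydroxybenzyl)benzyl]-4-methoxyphenyl}-3-phenylprop-2-en-1-one | COc1c(Cc2cc(Cc3ccccc3O)ccc2O)c(O)c(C(=O)/C=C/c2ccccc2)c(O)c1Cc1cc(Cc2ccccc2O)ccc1O | intermediate
13 | (2S)-5-hydroxy-6,8-bis[2-hydroxy-5-(2-hydroxybenzyl)benzyl]-7-methoxy-2-phenylchroman-4-one (5''-(2''''-hydroxybenzyl)uvarinol) | COc1c(Cc2cc(Cc3ccccc3O)ccc2O)c(O)c2c(c1Cc1cc(Cc3ccccc3O)ccc1O)O[C@H](c1ccccc1)CC2=O | target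

**Totals and risks**

Total step count: 5. Longest linear sequence: 5 steps (1/2 → 4 → 5 → 9 → 12 → 13).

The three steps most likely to fail:

Step 5 (enantioselective ring closure). The level and sense of induction on this hexaphenolic, doubly ortho-substituted chalcone are unproven, and uncatalysed closure of the 2',6'-dihydroxychalcone would erode the ee. The configuration is checked by ECD and chiral HPLC; the pseudo-enantiomer of the catalyst that furnishes the (2S)-flavanone is the one used. The fallback replaces asymmetric catalysis by resolution: it sets out from 12, which is cyclised without stereocontrol (NaOAc, EtOH, reflux) to the racemic flavanone F1. Preparative chiral SFC on amylose tris(3,5-dimethylphenylcarbamate) (CO2/MeOH) then delivers 13, where the route is rejoined. The unwanted (2R)-enantiomer F2 is reopened with KOH/EtOH to 12 and recycled.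

Step 4 (Claisen–Schmidt on the hexaphenol). The hexa-phenoxide may enolise sluggishly, and the chalcone may close partly to racemic flavanone during the acid quench. The fallback changes the order of events: it sets out from 6, which is condensed with 10 (KOH, EtOH, rt) to pinostrobin chalcone F3, an aldol in which only two phenoxides flank the ketone. F3 is then C-hydroxybenzylated twice with 5 (2.2 equiv) under resole-type basic conditions (2 M aq KOH/1,4-dioxane, 60 °C, Ar). Here the phenoxide of 5 expels hydroxide to give 7, which the ring A phenoxide of F3 captures at both free positions. The strongly basic medium keeps the enone ring-open, and cold acidification returns the route at 12.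

Step 1 (cross Friedel–Crafts of saligenin with methyl salicylate). Saligenin and the phenol ring of product 4 are both better nucleophiles than methyl salicylate, so oligomers, over-alkylation and some C3 isomer are expected; a yield of about 35–45% is realistic. The fallback masks the phenol of the electrophile: it sets out from 1, which is acetylated (Ac2O, pyridine, 4-(dimethylamino)pyridine) to 2-(acetoxymethyl)phenyl acetate F4, whose ring can no longer self-condense. Friedel–Crafts benzylation of 2 (5 equiv) catalysed by Sc(OTf)3 (MeNO2, 60 °C) gives methyl 5-(2-acetoxybenzyl)-2-hydroxybenzoate F5. LiAlH4 (THF, 0 °C → rt) then reduces the methyl ester and cleaves the aryl acetate in one operation, rejoining the route at 5.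

**Further compounds**

F1 | step 5 | racemic 5-hydroxy-6,8-bis[2-hydroxy-5-(2-hydroxybenzyl)benzyl]-7-methoxy-2-phenylchroman-4-one | COc1c(Cc2cc(Cc3ccccc3O)ccc2O)c(O)c2c(c1Cc1cc(Cc3ccccc3O)ccc1O)OC(c1ccccc1)CC2=O
F2 | step 5 | (2R)-5-hydroxy-6,8-bis[2-hydroxy-5-(2-hydroxybenzyl)benzyl]-7-methoxy-2-phenylchroman-4-one | COc1c(Cc2cc(Cc3ccccc3O)ccc2O)c(O)c2c(c1Cc1cc(Cc3ccccc3O)ccc1O)O[C@@H](c1ccccc1)CC2=O
F3 | step 4 | pinostrobin chalcone, (E)-1-(2,6-dihydroxy-4-methoxyphenyl)-3-phenylprop-2-en-1-one | COc1cc(O)c(C(=O)/C=C/c2ccccc2)c(O)c1
F4 | step 1 | 2-(acetoxymethyl)phenyl acetate | CC(=O)OCc1ccccc1OC(C)=O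
F5 | step 1 | methyl 5-(2-acetoxybenzyl)-2-hydroxybenzoate | COC(=O)c1cc(Cc2ccccc2OC(C)=O)ccc1O
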